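## Retrosynthetic overview

1. Cut the CH2 bridge last. This gives a 3-methylenepyran-2,4-dione (from the pyrone and an iminium C1 unit) and the only free aromatic C–H of the acyl-dihydrobenzofurandiol.
2. Cut both bonds of the dihydrofuran (Ar–CH2 and O–CH) at once. This is an enantioselective Pd [3+2] annulation of a C5 bis-allylic diacetate onto a symmetric 4-O-silyl acylphloroglucinol. C3/C5 and O2/O6 are equivalent in that substrate, and O4 is blocked so that the ring must close on the oxygen next to the acyl group.
3. The symmetric arene comes from phloroglucinol and (S)-2-methylbutanoic acid, which supplies the side-chain stereocentre.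
4. The pyrone ring is made separately in one step from a pentan-3-one silyl enol ether and malonyl dichloride.
5. Ring order: the arene is bought, the pyrone is built on a side branch, the dihydrofuran is formed in the key step, and the two halves are then joined.

Assumption: the sense of induction is taken by analogy with Trost-ligand cyclisations of 4-(2-hydroxyaryl)-2-methylbut-2-enyl esters, where the (R,R)-ligand gives the (R)-product. The (S,S)-ligand is therefore used for (S). If the sense proves opposite, the commercial antipode is used. 3-(Trimethylsilyloxy)pent-2-ene is taken as purchasable.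

## Route

**Step 1**
Reactants: 1 phloroglucinol; 2 (S)-2-methylbutanoic acid
Product: 3 (S)-2-methyl-1-(2,4,6-trihydroxyphenyl)butan-1-one
Conditions: BF3·OEt2 (neat, excess), 60 °C, 2 h; aq. NaOAc work-up
Reagents that add atoms: none
Why: This is a direct Friedel–Crafts acylation that stops at the mono-ketone because the BF2-chelated product is deactivated, and the strongly donor-conjugated, chelated carbonyl enolises poorly, so the purchased (S)-centre is carried through.

**Step 2**
Reactants: 3 (S)-2-methyl-1-(2,4,6-trihydroxyphenyl)butan-1-one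
Product: 4 (S)-1-[4-(tert-butyldimethylsilyloxy)-2,6-dihydroxyphenyl]-2-methylbutan-1-one
Conditions: TBSCl (1.0 equiv), imidazole (2 equiv), CH2Cl2/DMF, 0 °C
Reagents that add atoms: tert-butyldimethylsilyl chloride, CC(C)(C)[Si](C)(C)Cl
Why: This is a selective silyl ether formation at the unchelated, most acidic and least hindered 4-OH, while the 2- and 6-OH are hydrogen-bonded to the ketone, so ring symmetry is kept.

**Step 3**
Reactants: 5 2-methyl-2-vinyloxirane (isoprene monoxide, racemic)
Product: 6 2-methylbut-3-ene-1,2-diyl diacetate (racemic)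
Conditions: Ac2O (1.5 equiv), Bu4NOAc (5 mol %), 70 °C, sealed tube
Reagents that add atoms: acetic anhydride, CC(=O)OC(C)=O
Why: This is a nucleophile-catalysed acylative epoxide opening in which acetate attacks the primary epoxide carbon (SN2) and the tertiary alkoxide is acetylated by Ac2O, which regenerates acetate; acetyl migration is harmless because both oxygens end up acetylated.

**Step 4 (key step)**
Reactants: 4 (S)-1-[4-(tert-butyldimethylsilyloxy)-2,6-dihydroxyphenyl]-2-methylbutan-1-one; 6 2-methylbut-3-ene-1,2-diyl diacetate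
Product: 9 (S)-1-[(S)-4,6-dihydroxy-2-(prop-1-en-2-yl)-2,3-dihydrobenzofuran-7-yl]-2-methylbutan-1-one, via C-allylated allylic acetate 7 (not isolated), via 4-O-TBS dihydrobenzofuran 8 (not isolated)
Conditions: Pd2(dba)3·CHCl3 (2.5 mol %), (S,S)-DACH-phenyl Trost ligand (7.5 mol %), 6 (1.0 equiv), Et3N (2.2 equiv), CH2Cl2, 0 °C to rt; then KHF2 (2 equiv), MeOH, rt
Reagents that add atoms: none
Why: Proposed new method: only the tertiary acetate of 6 is allylic, so Pd(0) ionises it first and the phenoxide of 4 attacks as a carbon nucleophile through its dienone tautomer at the CH2 terminus (O-allylation is reversible under Pd) to give 7, whose primary acetate is now allylic and ionises to a 2-methyl π-allyl that equilibrates its faces by π-σ-π at the CH2 end in the Et3N/AcOH buffer, and the only free neighbouring oxygen (O2) closes 5-exo in the chiral pocket to set C2 as (S), after which KHF2 removes the phenolic TBS group; the closest known reaction types are the Pd-catalysed Tsuji–Trost [3+2] of 1,3-diketones with butenediyl diesters to 2-vinyldihydrofurans, Pd C-allylation of benzene polyols, and Trost asymmetric allylic etherification of (2-hydroxyaryl)-2-methylbutenyl esters to 2-isopropenyl-2,3-dihydrobenzofurans.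

**Step 5**
Reactants: 10 3-(trimethylsilyloxy)pent-2-ene (E/Z mixture); 11 malonyl dichloride
Product: 13 6-ethyl-4-hydroxy-5-methyl-2H-pyran-2-one, via 4-methyl-3,5-dioxoheptanoyl chloride 12 (not isolated)
Conditions: Et2O, −78 °C to rt
Reagents that add atoms: none
Why: C-acylation of the silyl enol ether by one acyl chloride, followed by enol O-acylation (lactonisation) by the second, gives the 4-hydroxy-2-pyrone directly (silyl enol ether/malonyl chloride pyrone synthesis).

**Step 6**
Reactants: 9 (S)-1-[(S)-4,6-dihydroxy-2-(prop-1-en-2-yl)-2,3-dihydrobenzofuran-7-yl]-2-methylbutan-1-one; 13 6-ethyl-4-hydroxy-5-methyl-2H-pyran-2-one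
Product: 16 CNP0261501.1 (target), via pyrone Mannich base 14 (not isolated), via 3-methylenepyran-2,4-dione 15 (not isolated)
Conditions: 13, CH2=NMe2+ I− (1.0 equiv), MeCN, 0 °C, 30 min; then 9 (1.0 equiv), 40 °C
Reagents that add atoms: Eschenmoser's salt (N,N-dimethylmethyleneiminium iodide), C=[N+](C)C.[I-]
Why: A Mannich reaction at pyrone C3 followed by loss of Me2NH gives a quinone-methide-like Michael acceptor that is captured in a Friedel–Crafts/Michael addition by C5 of 9, the only free aromatic position, under conditions too mild to touch the isopropenyl group or either stereocentre.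

## Compound list

| No. | Name | SMILES | Role |
|---|---|---|---|
| 1 | phloroglucinol | Oc1cc(O)cc(O)c1 | starting material |
| 2 | (S)-2-methylbutanoic acid | CC[C@H](C)C(=O)O | starting material |
| 3 | (S)-2-methyl-1-(2,4,6-trihydroxyphenyl)butan-1-one | CC[C@H](C)C(=O)c1c(O)cc(O)cc1O | intermediate |
| 4 | (S)-1-[4-(TBSO)-2,6-dihydroxyphenyl]-2-methylbutan-1-one | CC[C@H](C)C(=O)c1c(O)cc(O[Si](C)(C)C(C)(C)C)cc1O | intermediate |
| 5 | 2-methyl-2-vinyloxirane (racemic) | C=CC1(C)CO1 | starting material |
| 6 | 2-methylbut-3-ene-1,2-diyl diacetate (racemic) | C=CC(C)(OC(C)=O)COC(C)=O | intermediate |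
| 7 | (E)-4-{6-(TBSO)-2,4-dihydroxy-3-[(S)-2-methylbutanoyl]phenyl}-2-methylbut-2-enyl acetate | CC[C@H](C)C(=O)c1c(O)cc(O[Si](C)(C)C(C)(C)C)c(C/C=C(\C)COC(C)=O)c1O | intermediate (not isolated) |
| 8 | (S)-1-[(S)-4-(TBSO)-6-hydroxy-2-(prop-1-en-2-yl)-2,3-dihydrobenzofuran-7-yl]-2-methylbutan-1-one | C=C(C)[C@@H]1Cc2c(O[Si](C)(C)C(C)(C)C)cc(O)c(C(=O)[C@@H](C)CC)c2O1 | intermediate (not isolated) |
| 9 | (S)-1-[(S)-4,6-dihydroxy-2-(prop-1-en-2-yl)-2,3-dihydrobenzofuran-7-yl]-2-methylbutan-1-one | C=C(C)[C@@H]1Cc2c(O)cc(O)c(C(=O)[C@@H](C)CC)c2O1 | intermediate |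
| 10 | 3-(trimethylsilyloxy)pent-2-ene (E/Z mixture) | CC=C(CC)O[Si](C)(C)C | starting material |
| 11 | malonyl dichloride | O=C(Cl)CC(=O)Cl | starting material |
| 12 | 4-methyl-3,5-dioxoheptanoyl chloride | CCC(=O)C(C)C(=O)CC(=O)Cl | intermediate (not isolated) |
| 13 | 6-ethyl-4-hydroxy-5-methyl-2H-pyran-2-one | CCc1oc(=O)cc(O)c1C | intermediate |
| 14 | 3-[(dimethylamino)methyl]-6-ethyl-4-hydroxy-5-methyl-2H-pyran-2-one | CCc1oc(=O)c(CN(C)C)c(O)c1C | intermediate (not isolated) |
| 15 | 6-ethyl-5-methyl-3-methylidenepyran-2,4-dione | C=C1C(=O)OC(CC)=C(C)C1=O | intermediate (not isolated) |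
| 16 | CNP0261501.1: 3-({(S)-4,6-dihydroxy-7-[(S)-2-methylbutanoyl]-2-(prop-1-en-2-yl)-2,3-dihydrobenzofuran-5-yl}methyl)-6-ethyl-4-hydroxy-5-methyl-2H-pyran-2-one | C=C(C)[C@@H]1Cc2c(O)c(Cc3c(O)c(C)c(CC)oc3=O)c(O)c(C(=O)[C@@H](C)CC)c2O1 | target |

## Step count

- Total step count: 6
- Longest linear sequence: 4 (steps 1, 2, 4, 6)

## Steps most likely to fail

**Step 4.** Several things can go wrong in the tandem annulation:
- O-allylation may win over C-allylation.
- The π-allyl may lose a proton to give a diene.
- Selectivity may be low.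
- Pd may re-ionise the product ether and erode the ee.

The fallback sets out from 4 and drops π-allyl chemistry altogether.
- Acid-catalysed Friedel–Crafts prenylation of 4 (2-methylbut-3-en-2-ol, BF3·OEt2, dioxane) gives the 3-prenyl ketone F1.
- Shi epoxidation with the D-fructose-derived ketone and Oxone gives the (R)-epoxide F2.
- F2 is opened in the same pot by the neighbouring 2-OH, 5-exo with inversion, to the (S)-configured tertiary alcohol F3.
- Dehydration of F3 with Burgess reagent gives the isopropenyl compound.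
- The fallback rejoins the route at 8, just before the KHF2 treatment.

**Step 6.** The methide can be trapped by a second pyrone, giving the methylene-bis-pyrone, or two arenes can be bridged. The fallback sets out from 9 and fixes the C1 unit on the arene first.
- Magnesium-mediated ortho-formylation (MgCl2, Et3N, paraformaldehyde, MeCN) gives the 5-carbaldehyde F4.
- Proline-catalysed Knoevenagel condensation of F4 with 13 gives the arylidene-pyrandione F5.
- F5 is reduced in situ by Hantzsch ester (three-component reductive alkylation).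
- The fallback rejoins the route at 16.

**Step 1.** The α-stereocentre may partly racemise in hot Lewis acid, and some diacylation may occur. The fallback sets out from 1 and 2 and forms the ketone under anionic conditions.
- 1 is converted with MOMCl/iPr2NEt to the tris-MOM ether F6.
- 2 is converted with MeNH(OMe)·HCl/EDC to the Weinreb amide F7.
- F6 is lithiated (n-BuLi, THF, 0 °C) to the aryllithium F8.
- F8 is acylated with F7 at −78 °C to the ketone F9.
- The MOM groups of F9 are removed with dilute HCl in MeOH at rt.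
- The fallback rejoins the route at 3.

## Further compounds

F1 | step 4 | (S)-1-[4-(TBSO)-2,6-dihydroxy-3-(3-methylbut-2-enyl)phenyl]-2-methylbutan-1-one | CC[C@H](C)C(=O)c1c(O)cc(O[Si](C)(C)C(C)(C)C)c(CC=C(C)C)c1O
F2 | step 4 | (S)-1-[4-(TBSO)-3-{[(R)-3,3-dimethyloxiran-2-yl]methyl}-2,6-dihydroxyphenyl]-2-methylbutan-1-one | CC[C@H](C)C(=O)c1c(O)cc(O[Si](C)(C)C(C)(C)C)c(C[C@H]2OC2(C)C)c1O
F3 | step 4 | (S)-1-[(S)-4-(TBSO)-6-hydroxy-2-(2-hydroxypropan-2-yl)-2,3-dihydrobenzofuran-7-yl]-2-methylbutan-1-one | CC(C)(O)[C@@H]1Cc2c(O[Si](C)(C)C(C)(C)C)cc(O)c(C(=O)[C@@H](C)CC)c2O1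
F4 | step 6 | (S)-4,6-dihydroxy-7-[(S)-2-methylbutanoyl]-2-(prop-1-en-2-yl)-2,3-dihydrobenzofuran-5-carbaldehyde | C=C(C)[C@@H]1Cc2c(O)c(C=O)c(O)c(C(=O)[C@@H](C)CC)c2O1
F5 | step 6 | 3-(arylmethylidene)-6-ethyl-5-methylpyran-2,4-dione from F4 and 13 | C=C(C)[C@@H]1Cc2c(O)c(C=C3C(=O)OC(CC)=C(C)C3=O)c(O)c(C(=O)[C@@H](C)CC)c2O1
F6 | step 1 | 1,3,5-tris(methoxymethoxy)benzene | COCOc1cc(OCOC)cc(OCOC)c1
F7 | step 1 | (S)-N-methoxy-N,2-dimethylbutanamide | CC[C@H](C)C(=O)N(C)OC
F8 | step 1 | 2,4,6-tris(methoxymethoxy)phenyllithium | [Li]c1c(OCOC)cc(OCOC)cc1OCOC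
F9 | step 1 | (S)-2-methyl-1-[2,4,6-tris(methoxymethoxy)phenyl]butan-1-one | CC[C@H](C)C(=O)c1c(OCOC)cc(OCOC)cc1OCOC
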